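**Plan**

- Numbering: C1 lactone C=O, C2H=C3 ring alkene, C25 ring OCH2, C4 carbinol, C5H2, C6H=C7 (C24 hydroxymethyl on C7), C8H2, C9H2, C10 onward the farnesyl-derived chain.
- Cuts: the butenolide at C2=C3 (ring-closing metathesis) and at the C1–O ester bond; C3–C4 together with C5–C6; C7–C8 and C6–Br (carbocupration and bromination of a propargyl ether); C8–C9 (one-carbon extension of farnesyl bromide).
- Enabling feature: C4 is a secondary carbinol carbon lying between sp2 C3 of the butenolide ring and a CH2 (C5) that is bonded to sp2 C6. A vinyl group on boron (C4, C5), a second alkenyl group on the same boron (C3) and an alkenyl halide (C6) give this sp2C–CH(B)–CH2–sp2C array in one operation, and boron is then exchanged for OH.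
- Forward order: the chain bromide (C6–C24) is built first; the three-component coupling joins it to the C4–C5 vinyl unit and the C3/C25 unit; the only ring, the butenolide, is closed in the last step but one.
- Stereochemistry: C4 (R) comes from the chiral Mandyphos ligand on palladium and is carried through a stereoretentive C–B oxidation. The C6=C7 geometry comes from syn-carbocupration and stereoretentive bromination and coupling. The two chain (E)-alkenes come from (2E,6E)-farnesyl bromide.

Key step: step 8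

Assumption: (Sp,Sp)-Mandyphos, that is (αR,αR)-2,2′-bis(α-N,N-dimethylaminophenylmethyl)-(S,S)-1,1′-bis[bis(4-methoxy-3,5-dimethylphenyl)phosphino]ferrocene, is taken to place boron on the face that gives (R)-C4, by analogy with other sp2-carbon migrating groups on vinyl borates; if the sense were opposite, the mirror-image ligand would be used with no other change.

**Route**

Step 1
Reactants: 1 2-bromoprop-2-en-1-ol
Product: 2 1-{[(2-bromoprop-2-en-1-yl)oxy]methyl}-4-methoxybenzene
Conditions: NaH, PMBCl, n-Bu4NI (cat.), THF/DMF, 0 °C → rt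
Reagents that add atoms: 4-methoxybenzyl chloride, COc1ccc(CCl)cc1
Why: Williamson etherification of the primary allylic alkoxide; the alkenyl bromide is inert to NaH at this temperature.

Step 2
Reactants: 2 1-{[(2-bromoprop-2-en-1-yl)oxy]methyl}-4-methoxybenzene
Product: 3 2-[3-(4-methoxybenzyloxy)prop-1-en-2-yl]-4,4,5,5-tetramethyl-1,3,2-dioxaborolane
Conditions: B2pin2, PdCl2(PPh3)2 (3 mol %), PPh3 (6 mol %), KOPh, toluene, 50 °C
Reagents that add atoms: bis(pinacolato)diboron, CC1(C)OB(OC1(C)C)B1OC(C)(C)C(C)(C)O1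
Why: Miyaura borylation (oxidative addition of the 1,1-disubstituted alkenyl bromide to zerovalent palladium, phenoxide-assisted transmetalation with the diboron, reductive elimination) should give the alkenylboronate without disturbing the allylic ether.

Step 3
Reactants: 4 tetravinylstannane
Product: 5 vinyllithium
Conditions: n-BuLi, pentane, rt; precipitate collected, dissolved in THF and titrated
Reagents that add atoms: n-butyllithium, [Li]CCCC
Why: Tin–lithium exchange gives halide-free vinyllithium, which precipitates from pentane and is thereby separated from the butyltin by-product.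

Step 4
Reactants: 6 (2E,6E)-farnesyl bromide; 7 (chloromethyl)(isopropoxy)dimethylsilane
Product: 9 isopropoxydimethyl[(3E,7E)-4,8,12-trimethyltrideca-3,7,11-trien-1-yl]silane, via silylmethyl Grignard reagent 8 (not isolated)
Conditions: 7, Mg, THF, rt; then 6, Li2CuCl4 (3 mol %), THF, −20 → 0 °C; product used crude
Reagents that add atoms: none
Why: Copper-catalysed Grignard coupling at the primary allylic bromide should go by direct substitution because the γ-carbon is fully substituted, so the (E)-alkene is kept and C8 is added carrying a silicon mask for oxygen.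

Step 5
Reactants: 9 isopropoxydimethyl[(3E,7E)-4,8,12-trimethyltrideca-3,7,11-trien-1-yl]silane
Product: 10 (3E,7E)-4,8,12-trimethyltrideca-3,7,11-trien-1-ol (homofarnesol)
Conditions: 30 % H2O2, KF, KHCO3, THF/MeOH, rt
Reagents that add atoms: hydrogen peroxide, OO
Why: Tamao oxidation (fluoride-activated alkoxysilane, peroxide-induced shift of the alkyl group from silicon to oxygen); basic H2O2 does not epoxidise the trisubstituted alkenes.

Step 6
Reactants: 10 (3E,7E)-4,8,12-trimethyltrideca-3,7,11-trien-1-ol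
Product: 11 (3E,7E)-1-bromo-4,8,12-trimethyltrideca-3,7,11-triene (homofarnesyl bromide)
Conditions: CBr4, PPh3, CH2Cl2, 0 °C
Reagents that add atoms: carbon tetrabromide, BrC(Br)(Br)Br
Why: Appel reaction converts the primary alcohol into the bromide under neutral conditions that leave the triene untouched.

Step 7
Reactants: 11 (3E,7E)-1-bromo-4,8,12-trimethyltrideca-3,7,11-triene; 12 tert-butyldimethyl(prop-2-yn-1-yloxy)silane
Product: 16 tert-butyl{[(2E,5E,9E)-2-(bromomethylidene)-6,10,14-trimethylpentadeca-5,9,13-trien-1-yl]oxy}dimethylsilane, via homofarnesylmagnesium bromide 13 (not isolated), via homofarnesylcopper 14 (not isolated), via alkenylcopper adduct 15 (not isolated)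
Conditions: Mg, Et2O, rt; CuBr (1 equiv), Et2O, −35 °C; 12 (slight excess), −25 °C; NBS, THF, −40 °C; aq. NH4Cl
Reagents that add atoms: N-bromosuccinimide, O=C1CCC(=O)N1Br
Why: Syn-carbocupration of a terminal alkyne places the alkyl group on the internal carbon (C7) and copper on the terminal carbon (C6) on the same face, the bulky, weakly coordinating silyl ether in Et2O being expected to disfavour the oxygen-guided opposite orientation; NBS then replaces copper by bromine with retention, and a sulfide-free copper source is chosen so that NBS is not consumed by Me2S.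

Step 8
Reactants: 3 2-[3-(4-methoxybenzyloxy)prop-1-en-2-yl]-4,4,5,5-tetramethyl-1,3,2-dioxaborolane; 5 vinyllithium; 16 tert-butyl{[(2E,5E,9E)-2-(bromomethylidene)-6,10,14-trimethylpentadeca-5,9,13-trien-1-yl]oxy}dimethylsilane
Product: 18 2-[(3R,5E,9E,13E)-6-{[(tert-butyldimethylsilyl)oxy]methyl}-2-[(4-methoxybenzyloxy)methyl]-10,14,18-trimethylnonadeca-1,5,9,13,17-pentaen-3-yl]-4,4,5,5-tetramethyl-1,3,2-dioxaborolane, via lithium alkenyl(vinyl)borate 17 (not isolated)
Conditions: 3 + 5, THF, 0 °C → rt; then 16, Pd(OAc)2 (3 mol %), (Sp,Sp)-Mandyphos (3.6 mol %), KOTf (2 equiv), THF, 60 °C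
Reagents that add atoms: none
Why: Vinyllithium adds to boron of 3 to give the four-coordinate borate 17, while oxidative addition of 16 to zerovalent palladium–Mandyphos and removal of bromide by KOTf give a cationic alkenylpalladium that binds the unsubstituted vinyl group of 17. The 2-substituted propenyl group then shifts from boron to C4 anti to palladium as the C5–Pd bond forms, and reductive elimination joins C5 to C6 with retention of the bromide geometry, so that C3–C4 and C5–C6 are made and no ring is closed. The closest known reaction type is the enantioselective palladium-catalysed conjunctive cross-coupling of bis(alkenyl)borates with sp2 electrophiles, halides included when a triflate salt is present. The C4 stereocentre is set by the ligand-controlled choice of the vinyl face to which palladium binds. The step needs palladium to bind the vinyl rather than the 1,1-disubstituted alkenyl group (secured by sterics) and the metallate shift to outrun direct alkenyl transfer to palladium (secured by the α-branch of the migrating group and the cationic metal centre). The PMB ether, a poor leaving group, should resist β-elimination from the borate.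

Step 9
Reactants: 18 the C4 pinacol boronate
Product: 19 (3R,5E,9E,13E)-6-{[(tert-butyldimethylsilyl)oxy]methyl}-2-[(4-methoxybenzyloxy)methyl]-10,14,18-trimethylnonadeca-1,5,9,13,17-pentaen-3-ol
Conditions: 30 % H2O2, 3 M aq. NaOH, THF, 0 °C → rt
Reagents that add atoms: hydrogen peroxide, OO
Why: Hydroperoxide adds to boron and C4 migrates from boron to oxygen with retention and without allylic transposition, so the configuration set in step 8 becomes that of the (R)-carbinol.

Step 10
Reactants: 19 the C4 alcohol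
Product: 20 (3R,5E,9E,13E)-3-[(tert-butyldimethylsilyl)oxy]-6-{[(tert-butyldimethylsilyl)oxy]methyl}-2-[(4-methoxybenzyloxy)methyl]-10,14,18-trimethylnonadeca-1,5,9,13,17-pentaene
Conditions: TBSCl, imidazole, DMAP (cat.), DMF, rt
Reagents that add atoms: tert-butyldimethylsilyl chloride, CC(C)(C)[Si](C)(C)Cl
Why: Silylation masks the secondary allylic C4 hydroxyl so that C25–OH alone is acylated later.

Step 11
Reactants: 20 the bis-silyl PMB ether
Product: 21 (3R,5E,9E,13E)-3-[(tert-butyldimethylsilyl)oxy]-6-{[(tert-butyldimethylsilyl)oxy]methyl}-10,14,18-trimethyl-2-methylidenenonadeca-5,9,13,17-tetraen-1-ol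
Conditions: DDQ, CH2Cl2/pH 7 buffer, 0 °C
Reagents that add atoms: none
Why: Oxidative PMB cleavage (hydride abstraction at the electron-rich benzylic position, hydrolysis of the oxocarbenium ion) leaves silyl ethers and isolated alkenes untouched.

Step 12
Reactants: 21 the C25 alcohol; 22 acryloyl chloride
Product: 23 (3R,5E,9E,13E)-3-[(tert-butyldimethylsilyl)oxy]-6-{[(tert-butyldimethylsilyl)oxy]methyl}-10,14,18-trimethyl-2-methylidenenonadeca-5,9,13,17-tetraen-1-yl acrylate
Conditions: 22, Et3N, CH2Cl2, −78 → 0 °C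
Reagents that add atoms: none
Why: Acylation of the primary allylic alcohol installs C1 and C2 as the acrylate needed for ring closure.

Step 13
Reactants: 23 the acrylate
Product: 24 4-[(1R,3E,7E,11E)-1-[(tert-butyldimethylsilyl)oxy]-4-{[(tert-butyldimethylsilyl)oxy]methyl}-8,12,16-trimethylheptadeca-3,7,11,15-tetraen-1-yl]furan-2(5H)-one
Conditions: second-generation Grubbs catalyst (10 mol %), CH2Cl2 (high dilution), 40 °C
Reagents that add atoms: none
Why: Ring-closing metathesis between the acrylate and the 1,1-disubstituted C3 alkene forms C2=C3 and closes the five-membered unsaturated lactone with loss of ethylene, a closure expected to outpace metathesis at the hindered trisubstituted chain alkenes.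

Step 14
Reactants: 24 the bis-silyl butenolide
Product: 25 hippolide C, 4-[(1R,3E,7E,11E)-1-hydroxy-4-(hydroxymethyl)-8,12,16-trimethylheptadeca-3,7,11,15-tetraen-1-yl]furan-2(5H)-one
Conditions: HF·pyridine, pyridine, THF, 0 °C → rt
Reagents that add atoms: none
Why: Buffered fluoride cleaves both silyl ethers without the basic conditions that could deprotonate the butenolide at the γ-positions and so endanger C4.

**Compound list**

1 | 2-bromoprop-2-en-1-ol | C=C(Br)CO | starting material
2 | 1-{[(2-bromoprop-2-en-1-yl)oxy]methyl}-4-methoxybenzene | C=C(Br)COCc1ccc(OC)cc1 | intermediate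
3 | 2-[3-(4-methoxybenzyloxy)prop-1-en-2-yl]-4,4,5,5-tetramethyl-1,3,2-dioxaborolane | C=C(COCc1ccc(OC)cc1)B1OC(C)(C)C(C)(C)O1 | intermediate
4 | tetravinylstannane | C=C[Sn](C=C)(C=C)C=C | starting material
5 | vinyllithium | [Li]C=C | intermediate
6 | (2E,6E)-1-bromo-3,7,11-trimethyldodeca-2,6,10-triene (farnesyl bromide) | CC(C)=CCC/C(C)=C/CC/C(C)=C/CBr | starting material
7 | (chloromethyl)(isopropoxy)dimethylsilane | CC(C)O[Si](C)(C)CCl | starting material
8 | [(isopropoxydimethylsilyl)methyl]magnesium chloride | CC(C)O[Si](C)(C)C[Mg]Cl | intermediate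
9 | isopropoxydimethyl[(3E,7E)-4,8,12-trimethyltrideca-3,7,11-trien-1-yl]silane | CC(C)=CCC/C(C)=C/CC/C(C)=C/CC[Si](C)(C)OC(C)C | intermediate
10 | (3E,7E)-4,8,12-trimethyltrideca-3,7,11-trien-1-ol | CC(C)=CCC/C(C)=C/CC/C(C)=C/CCO | intermediate
11 | (3E,7E)-1-bromo-4,8,12-trimethyltrideca-3,7,11-triene | CC(C)=CCC/C(C)=C/CC/C(C)=C/CCBr | intermediate
12 | tert-butyldimethyl(prop-2-yn-1-yloxy)silane | C#CCO[Si](C)(C)C(C)(C)C | starting material
13 | [(3E,7E)-4,8,12-trimethyltrideca-3,7,11-trien-1-yl]magnesium bromide | CC(C)=CCC/C(C)=C/CC/C(C)=C/CC[Mg]Br | intermediate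
14 | [(3E,7E)-4,8,12-trimethyltrideca-3,7,11-trien-1-yl]copper (as its MgBr2 complex) | CC(C)=CCC/C(C)=C/CC/C(C)=C/CC[Cu] | intermediate
15 | [(1E,5E,9E)-2-{[(tert-butyldimethylsilyl)oxy]methyl}-6,10,14-trimethylpentadeca-1,5,9,13-tetraen-1-yl]copper, copper cis to the chain | CC(C)=CCC/C(C)=C/CC/C(C)=C/CC/C(=C\[Cu])CO[Si](C)(C)C(C)(C)C | intermediate
16 | tert-butyl{[(2E,5E,9E)-2-(bromomethylidene)-6,10,14-trimethylpentadeca-5,9,13-trien-1-yl]oxy}dimethylsilane | CC(C)=CCC/C(C)=C/CC/C(C)=C/CC/C(=C\Br)CO[Si](C)(C)C(C)(C)C | intermediate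
17 | lithium [3-(4-methoxybenzyloxy)prop-1-en-2-yl](vinyl)(pinacolato)borate | [Li+].C=C[B-]1(C(=C)COCc2ccc(OC)cc2)OC(C)(C)C(C)(C)O1 | intermediate
18 | 2-[(3R,5E,9E,13E)-6-{[(tert-butyldimethylsilyl)oxy]methyl}-2-[(4-methoxybenzyloxy)methyl]-10,14,18-trimethylnonadeca-1,5,9,13,17-pentaen-3-yl]-4,4,5,5-tetramethyl-1,3,2-dioxaborolane | CC(C)=CCC/C(C)=C/CC/C(C)=C/CC/C(=C\C[C@@H](B1OC(C)(C)C(C)(C)O1)C(=C)COCc1ccc(OC)cc1)CO[Si](C)(C)C(C)(C)C | intermediate
19 | (3R,5E,9E,13E)-6-{[(tert-butyldimethylsilyl)oxy]methyl}-2-[(4-methoxybenzyloxy)methyl]-10,14,18-trimethylnonadeca-1,5,9,13,17-pentaen-3-ol | CC(C)=CCC/C(C)=C/CC/C(C)=C/CC/C(=C\C[C@@H](O)C(=C)COCc1ccc(OC)cc1)CO[Si](C)(C)C(C)(C)C | intermediate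
20 | (3R,5E,9E,13E)-3-[(tert-butyldimethylsilyl)oxy]-6-{[(tert-butyldimethylsilyl)oxy]methyl}-2-[(4-methoxybenzyloxy)methyl]-10,14,18-trimethylnonadeca-1,5,9,13,17-pentaene | CC(C)=CCC/C(C)=C/CC/C(C)=C/CC/C(=C\C[C@@H](O[Si](C)(C)C(C)(C)C)C(=C)COCc1ccc(OC)cc1)CO[Si](C)(C)C(C)(C)C | intermediate
21 | (3R,5E,9E,13E)-3-[(tert-butyldimethylsilyl)oxy]-6-{[(tert-butyldimethylsilyl)oxy]methyl}-10,14,18-trimethyl-2-methylidenenonadeca-5,9,13,17-tetraen-1-ol | CC(C)=CCC/C(C)=C/CC/C(C)=C/CC/C(=C\C[C@@H](O[Si](C)(C)C(C)(C)C)C(=C)CO)CO[Si](C)(C)C(C)(C)C | intermediate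
22 | acryloyl chloride | C=CC(=O)Cl | starting material
23 | (3R,5E,9E,13E)-3-[(tert-butyldimethylsilyl)oxy]-6-{[(tert-butyldimethylsilyl)oxy]methyl}-10,14,18-trimethyl-2-methylidenenonadeca-5,9,13,17-tetraen-1-yl acrylate | CC(C)=CCC/C(C)=C/CC/C(C)=C/CC/C(=C\C[C@@H](O[Si](C)(C)C(C)(C)C)C(=C)COC(=O)C=C)CO[Si](C)(C)C(C)(C)C | intermediate
24 | 4-[(1R,3E,7E,11E)-1-[(tert-butyldimethylsilyl)oxy]-4-{[(tert-butyldimethylsilyl)oxy]methyl}-8,12,16-trimethylheptadeca-3,7,11,15-tetraen-1-yl]furan-2(5H)-one | CC(C)=CCC/C(C)=C/CC/C(C)=C/CC/C(=C\C[C@@H](O[Si](C)(C)C(C)(C)C)C1=CC(=O)OC1)CO[Si](C)(C)C(C)(C)C | intermediate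
25 | hippolide C, 4-[(1R,3E,7E,11E)-1-hydroxy-4-(hydroxymethyl)-8,12,16-trimethylheptadeca-3,7,11,15-tetraen-1-yl]furan-2(5H)-one | CC(C)=CCC/C(C)=C/CC/C(C)=C/CC/C(=C\C[C@@H](O)C1=CC(=O)OC1)CO | target

**Count and risks**

Total steps: 14. Longest linear sequence: 11 steps (steps 4 to 14, from farnesyl bromide 6 to 25).

Step 7 (most likely to fail). The alkylcopper may add in the opposite orientation, with copper on the internal carbon under the influence of the propargylic oxygen, and the adduct may then lose silyloxide to an allene; electrophilic bromine may also attack chain alkenes. The fallback sets out from 11 and 12 and comes back at 16. Bromide 11 would be turned into (3E,7E)-1-iodo-4,8,12-trimethyltrideca-3,7,11-triene F1 (NaI, acetone). Alkyne 12 would then undergo copper-catalysed syn-alkylboration (B2pin2, CuCl, Xantphos, NaOt-Bu, F1, THF), in which boron goes to the terminal carbon and the alkyl group to the internal one, to give 2-[(1E,5E,9E)-2-{[(tert-butyldimethylsilyl)oxy]methyl}-6,10,14-trimethylpentadeca-1,5,9,13-tetraen-1-yl]-4,4,5,5-tetramethyl-1,3,2-dioxaborolane F2. Treatment with CuBr2 in aqueous methanol would exchange boron for bromine with retention and deliver 16.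

Step 8. Direct alkenyl–alkenyl transfer to palladium may compete with the metallate shift, palladium may bind the wrong alkenyl group, residual bromide may block the cationic palladium, or facial discrimination may be insufficient. The fallback sets out from 16 and 3 and comes back at 18; it gives up the three-component union but forms C3–C4 by the same shift of the alkenyl group from boron to C4. Bromine–lithium exchange on 16 (t-BuLi, Et2O, −78 °C) would give [(1E,5E,9E)-2-{[(tert-butyldimethylsilyl)oxy]methyl}-6,10,14-trimethylpentadeca-1,5,9,13-tetraen-1-yl]lithium F3. Opening of oxirane with BF3·OEt2 would give (3E,7E,11E)-4-{[(tert-butyldimethylsilyl)oxy]methyl}-8,12,16-trimethylheptadeca-3,7,11,15-tetraen-1-ol F4, and carbamoylation (i-Pr2NCOCl, Et3N) would give its N,N-diisopropylcarbamate F5. Deprotonation with s-BuLi/(−)-sparteine (Et2O, −78 °C), which removes the pro-S hydrogen, should give the (S)-α-lithiated carbamate F6. Stereoretentive trapping with 3 would give the lithium boronate complex F7, and warming with MgBr2·OEt2 should bring about 1,2-migration with inversion to give (R)-18.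

Step 13. The catalyst may engage the chain alkenes (truncation at the terminal isopropylidene, oligomerisation) faster than it closes the ring between an electron-poor acrylate and a hindered 1,1-disubstituted alkene. The fallback sets out from 5 and 16 and comes back at 25; it derives the butenolide from a furan instead of by metathesis. Purchased furan-3-ylboronic acid pinacol ester F8 and 5 would give lithium (furan-3-yl)(vinyl)(pinacolato)borate F9, which under the conditions of step 8 with 16 should give 2-[(1R,3E,7E,11E)-4-{[(tert-butyldimethylsilyl)oxy]methyl}-1-(furan-3-yl)-8,12,16-trimethylheptadeca-3,7,11,15-tetraen-1-yl]-4,4,5,5-tetramethyl-1,3,2-dioxaborolane F10. Oxidation (H2O2, NaOH) would give (1R,3E,7E,11E)-4-{[(tert-butyldimethylsilyl)oxy]methyl}-1-(furan-3-yl)-8,12,16-trimethylheptadeca-3,7,11,15-tetraen-1-ol F11. Singlet oxygen (O2, light, rose bengal, i-Pr2NEt, CH2Cl2, −78 °C), with the hindered base removing the ring proton remote from the side chain, would give 5-hydroxy-4-[(1R,3E,7E,11E)-1-hydroxy-4-{[(tert-butyldimethylsilyl)oxy]methyl}-8,12,16-trimethylheptadeca-3,7,11,15-tetraen-1-yl]furan-2(5H)-one F12. Reduction with NaBH4 and acidic work-up would give 4-[(1R,3E,7E,11E)-1-hydroxy-4-{[(tert-butyldimethylsilyl)oxy]methyl}-8,12,16-trimethylheptadeca-3,7,11,15-tetraen-1-yl]furan-2(5H)-one F13, and HF·pyridine would give 25.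

**Further compounds**

F1 | step 7 | (3E,7E)-1-iodo-4,8,12-trimethyltrideca-3,7,11-triene | CC(C)=CCC/C(C)=C/CC/C(C)=C/CCI
F2 | step 7 | 2-[(1E,5E,9E)-2-{[(tert-butyldimethylsilyl)oxy]methyl}-6,10,14-trimethylpentadeca-1,5,9,13-tetraen-1-yl]-4,4,5,5-tetramethyl-1,3,2-dioxaborolane | CC(C)=CCC/C(C)=C/CC/C(C)=C/CC/C(=C\B1OC(C)(C)C(C)(C)O1)CO[Si](C)(C)C(C)(C)C
F3 | step 8 | [(1E,5E,9E)-2-{[(tert-butyldimethylsilyl)oxy]methyl}-6,10,14-trimethylpentadeca-1,5,9,13-tetraen-1-yl]lithium | CC(C)=CCC/C(C)=C/CC/C(C)=C/CC/C(=C\[Li])CO[Si](C)(C)C(C)(C)C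
F4 | step 8 | (3E,7E,11E)-4-{[(tert-butyldimethylsilyl)oxy]methyl}-8,12,16-trimethylheptadeca-3,7,11,15-tetraen-1-ol | CC(C)=CCC/C(C)=C/CC/C(C)=C/CC/C(=C\CCO)CO[Si](C)(C)C(C)(C)C
F5 | step 8 | (3E,7E,11E)-4-{[(tert-butyldimethylsilyl)oxy]methyl}-8,12,16-trimethylheptadeca-3,7,11,15-tetraen-1-yl N,N-diisopropylcarbamate | CC(C)=CCC/C(C)=C/CC/C(C)=C/CC/C(=C\CCOC(=O)N(C(C)C)C(C)C)CO[Si](C)(C)C(C)(C)C
F6 | step 8 | (S)-α-lithiated carbamate derived from F5 (sparteine complex) | CC(C)=CCC/C(C)=C/CC/C(C)=C/CC/C(=C\C[C@H]([Li])OC(=O)N(C(C)C)C(C)C)CO[Si](C)(C)C(C)(C)C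
F7 | step 8 | lithium boronate complex of F6 with 3 | [Li+].CC(C)=CCC/C(C)=C/CC/C(C)=C/CC/C(=C\C[C@H]([B-]1(C(=C)COCc2ccc(OC)cc2)OC(C)(C)C(C)(C)O1)OC(=O)N(C(C)C)C(C)C)CO[Si](C)(C)C(C)(C)C
F8 | step 13 | 2-(furan-3-yl)-4,4,5,5-tetramethyl-1,3,2-dioxaborolane (purchased) | CC1(C)OB(c2ccoc2)OC1(C)C
F9 | step 13 | lithium (furan-3-yl)(vinyl)(pinacolato)borate | [Li+].C=C[B-]1(c2ccoc2)OC(C)(C)C(C)(C)O1
F10 | step 13 | 2-[(1R,3E,7E,11E)-4-{[(tert-butyldimethylsilyl)oxy]methyl}-1-(furan-3-yl)-8,12,16-trimethylheptadeca-3,7,11,15-tetraen-1-yl]-4,4,5,5-tetramethyl-1,3,2-dioxaborolane | CC(C)=CCC/C(C)=C/CC/C(C)=C/CC/C(=C\C[C@@H](B1OC(C)(C)C(C)(C)O1)c1ccoc1)CO[Si](C)(C)C(C)(C)C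
F11 | step 13 | (1R,3E,7E,11E)-4-{[(tert-butyldimethylsilyl)oxy]methyl}-1-(furan-3-yl)-8,12,16-trimethylheptadeca-3,7,11,15-tetraen-1-ol | CC(C)=CCC/C(C)=C/CC/C(C)=C/CC/C(=C\C[C@@H](O)c1ccoc1)CO[Si](C)(C)C(C)(C)C
F12 | step 13 | 5-hydroxy-4-[(1R,3E,7E,11E)-1-hydroxy-4-{[(tert-butyldimethylsilyl)oxy]methyl}-8,12,16-trimethylheptadeca-3,7,11,15-tetraen-1-yl]furan-2(5H)-one (both C5 epimers) | CC(C)=CCC/C(C)=C/CC/C(C)=C/CC/C(=C\C[C@@H](O)C1=CC(=O)OC1O)CO[Si](C)(C)C(C)(C)C
F13 | step 13 | 4-[(1R,3E,7E,11E)-1-hydroxy-4-{[(tert-butyldimethylsilyl)oxy]methyl}-8,12,16-trimethylheptadeca-3,7,11,15-tetraen-1-yl]furan-2(5H)-one | CC(C)=CCC/C(C)=C/CC/C(C)=C/CC/C(=C\C[C@@H](O)C1=CC(=O)OC1)CO[Si](C)(C)C(C)(C)C
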